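All runs stem from a simulated flask with made-up constants.

A ratio of two rates, the making of target over its drain, is the rough estimate I start from in these flasks.

in all of them: substrate 20 mM; second catalyst 0.20 mM
- elm: coupling partner 24 mM; free catalyst 31 µM; run made earlier
- maple: coupling partner 24 mM; free catalyst 81 µM; run made earlier
- summer: coupling partner 24.0 mM; free catalyst 22 µM; time 2.0 h
- spring: coupling partner 24.0 mM; free catalyst 66 µM; time 2.0 h

| elm: time / min | elm: target / % | maple: time / min | maple: target / % |
|---|---|---|---|
| 10.0 | 4 | 10.0 | 9 |
| 20.0 | 7 | 20.0 | 15 |
| 30.0 | 7 | 30.0 | 24 |
| 60.0 | 14 | 60.0 | 28 |
| 120 | 12 | 120 | 25 |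

(readings scatter by 1.5 percentage points)
* which of the two there is more of at the end, summer (over-reaction product / target)
* which of the two there is more of at the end, spring (over-reaction product / target)
* final target, as a percentage of the substrate charged, in summer
* final target, as a percentage of the substrate charged, in spring
- the numbers in the tables scatter with a standard deviation of 1.5 percentage points

1. In the maple run I read the making rate from the first 30.0 min, which gives 0.00800 min⁻¹ of the charged substrate, and I take the plateau as the mean of the last two readings, 26.5%.

2. Where the maple readings level off I take making and drain as about equal, so I read an apparent drain constant of 0.0302 min⁻¹, a half-life of 23.0 min, which is a rough figure that pairs the early making with the later plateau; since that is shorter than the 2.0 h of the new flasks, I expect target to be past its rise at the end, with over-reaction product ahead of it in summer and in spring.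

3. The gain, the plateau share of target per unit of c(free catalyst), is then 3.27 mM⁻¹ in maple and, as a reading from elm, 4.19 mM⁻¹.

4. I use the run nearer in c(free catalyst) for each flask, so I commit to 9.23% target in summer and 21.6% in spring.

The forecast, which scales by one gain where I use two, says over-reaction product for summer and over-reaction product for spring, with 9% (6.5% to 11.5%) and 22% (17% to 27%) target, on the grounds that target is “drained to over-reaction product at a fixed first-order rate”.

    coupling partner + target → over-reaction product (k = 0.0151 L mol⁻¹ s⁻¹)
    coupling partner + second catalyst + intermediate → second catalyst + target (k = 253 L² mol⁻² s⁻¹)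
    2 substrate → homo dimer (k = 0.0171 L mol⁻¹ s⁻¹)
    substrate + free catalyst ⇌ free catalyst + intermediate (K = 2.20, k = 6.29 L mol⁻¹ s⁻¹)

In summer the half-life of target by the step with coupling partner, the other concentrations as charged, is 0.53 h, short against 2.0 h, and that flask ends with 9.08% target beside 16.5% over-reaction product, while spring ends with 21.1% beside 27.5%, a gain of 3.19 mM⁻¹ against the 3.27 mM⁻¹ read from maple. In a further flask, like spring but with 0.11 mM of free catalyst, the gain 3.27 mM⁻¹ gives 36.0%, and the flask holds 27.7%.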